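## Structural features

The target is a halogenated C15 acetogenin with a single ring, an eight-membered cyclic ether (oxocene) made of O, C7, C8, C9, C10, C11, C12 and C13. The ring carries an ethyl group (C14–C15) on C13 and a six-carbon chain (C1–C6) on C7, and these two ether carbons are cis across the oxygen (7R,13R). Inside the ring lie a trisubstituted chloroalkene C9=C10(Cl), cis with respect to the ring carbons and therefore E by the CIP rules, and a secondary bromide at C12 (S), trans to the neighbouring ethyl group. The side chain adds the contiguous triad C5(Cl)–C6(OH)–C7(O), in which chloride and hydroxyl are syn (5S,6S) and the hydroxyl is also syn to the ring oxygen, and it ends in a (Z)-enyne (C1–C4). Fragile groups are the chlorohydrin with its allylic chloride (epoxide closure with base), the β-alkoxy bromide (elimination, oxonium participation) and the (Z)-enyne with its terminal alkyne. The vinyl chloride is robust but rules out a simple ring-closing metathesis at C9=C10. The real difficulty is the eight-membered ring closure with control of C7 relative to C13, followed by three carbon–halogen bonds that must be placed without scrambling. The key step uses the fact that C7 is an ether carbon whose exocyclic neighbour C6 can be an alkene carbon: C5–C6–C7 can act as an allyl electrophile whose substituted end C7 is attacked by the C13 hydroxyl, while the cis C9=C10 bond holds the two ends of the C7–C13 tether close.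

## Logic of the disconnections

**31 ⇒ 30 ⇒ 26 + 29.** The C1–Si bond of 30 is a trivial cut; the real one is the C3=C4 double bond. This removes the most fragile unit, the (Z)-enyne, so that it is added in the last carbon–carbon bond-forming step, and 26 carries only a vinyl group. The forward cross-metathesis must be Z-selective and must tolerate the free chlorohydrin, the bromide and the ring chloroalkene; the final desilylation must not close the chlorohydrin to an epoxide. 29 is cut at C2–C3 into 27 and 28.

**26 ⇒ 22 + 23.** The C5–C6 bond is cut. Both side-chain stereocentres and the C5 chlorine then come from one addition of a three-carbon unit to an aldehyde. The forward step needs a (Z)-γ-chloroallyl reagent (Cl/OH syn) whose chiral ligands overrule the intrinsic facial preference of the α-alkoxy aldehyde 22, because the target has O6 syn to the ring oxygen.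

**22 ⇒ 20 ⇒ 19 ⇒ 18.** The C6 aldehyde is traced to a vinyl group (C=C cut), the C12–Br bond to a C12–O bond of opposite configuration, and the free O12–H to its MOM ether. Brominating before the aldehyde is unmasked means 19 has a single hydroxyl, so O6 never needs protection. The demands are SN2 inversion at C12 without participation of the ring oxygen, and cleavage of the monosubstituted alkene in the presence of the chloroalkene.

**18 ⇒ 17.** The O–C7 bond is cut (key disconnection). The ring and the C7 stereocentre disappear and an acyclic chain with only the C12/C13 pair remains; C5–C7 becomes an allyl electrophile and O13 the nucleophile. The forward step must attack the substituted allyl terminus (eight- rather than ten-membered ring), on the face that gives 7R, and intramolecularly; O12 has to stay blocked so that it cannot close a seven-membered ether.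

**17 ⇒ 15 + 16, 15 ⇒ 14.** The C6=C7 double bond is cut, so the ionisable carbonate is attached last and is not carried through earlier steps. The cross-metathesis must give the E alkene and leave the chloroalkene alone; O13 is freed just before (14 → 15).

**14 ⇒ 12 + 13, 12 ⇒ 10 + 11.** The C8–C9 bond is cut, then the C9–I and C10–Cl bonds. The trisubstituted chloroalkene, awkward to make by olefination, is reduced to a terminal alkyne: anti addition of 11 fixes the geometry, and the iodine of 12 is the handle for coupling with 13. The demands are Markovnikov anti addition without participation of the oxygen substituents, and coupling at C–I only without isomerising the skipped diene.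

**10 ⇒ 9 ⇒ 8 ⇒ 6 ⇒ 5.** C9 is removed (the alkyne comes from the C10 aldehyde by one-carbon homologation), and the aldehyde is traced to the terminal alkene of 5 by anti-Markovnikov hydration; O13 is silylated for this stretch. These are standard functional-group changes; the only demand is that O12 is not lost from 9 by β-elimination.

**5 ⇒ 1 + 2.** The C12–C13 bond is cut. One step builds the vicinal syn diol with both stereocentres and with the two oxygens already differentiated (O12 as MOM ether, O13 free). It needs a (Z)-alkoxyallyl reagent and enantiofacial control by chiral boron ligands.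

## Other disconnections considered

**Alternative 1:** The cut is the C11–C12 bond, formed while the C9–O bond of a six-membered ketene acetal breaks.
- Forward key step: ketene acetal A2 (a 2-methylidene-1,3-dioxane with a 1-chlorovinyl group on C9) would undergo a [3,3] Claisen shift that expands the ring by two atoms to the eight-membered lactone A1.
- In its favour: the ring arises by a pericyclic ring expansion rather than an end-to-end closure, so no high dilution is needed; the geometry of C9=C10(Cl) is dictated by the cyclic transition state; C7 comes from the chiral pool.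
- Against it here: A1 has neither the ethyl group nor any function at C12. C13 is a lactone carbonyl that must still become the ethyl-bearing ether carbon cis to C7, C12 must be oxygenated and brominated, and the C6 benzyl ether must be taken to the aldehyde. A2 would have to be generated in situ at high temperature with the chlorovinyl group in place.
- Comparison: on the mechanism of ring formation this alternative is the better one (a ring expansion of a known type against an eight-membered closure that has not been shown). On alkene geometry the two are equal, since both fix it stereospecifically. On structure and step economy the chosen plan is ahead: its closure creates C7 with C12 and C13 already in place, whereas A1 carries one stereocentre and needs a long sequence at C12 and C13.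

**Alternative 2:** The cut takes C10 out of the ring (bonds C9–C10 and C10–C11).
- Forward key step: dichlorocarbene would add to the C9=C11 silyl enol ether A4 of a seven-membered cyclic ether, and the siloxydichlorocyclopropane would open with loss of chloride and the silyl group to the eight-membered 2-chloroenone A3.
- In its favour: the end-to-end closure is moved to a seven-membered ring; C10 and its chlorine arrive together; C7, C12 and C13 are all in place before the expansion.
- Against it here: A3 has the double bond at C10=C11 and a carbonyl at C9, so a reduction and a 1,3-reductive transposition are needed to reach C9=C10(Cl)–C11H2. A4 must be formed regioselectively towards C11, next to the C12 ether that can be lost by elimination. Carbene generation needs base or heat, and the C6 ether still has to be adjusted.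
- Comparison: in ring-size kinetics the alternative is the better. In carrying the C12/C13 pair in from the start the two are equal. The chosen plan is ahead in placing the chloroalkene correctly before ring closure, with no redox corrections afterwards, which makes it shorter.

**Alternative 3:** The cut is C12–C13.
- Forward key step: under BF3·OEt2 the oxygen-bearing carbon C13 of the γ-alkoxyallylstannane in A6 would add to the C12 aldehyde, closing the ring to A5 and creating the C12 hydroxyl and C13 vinyl stereocentres.
- In its favour: a carbon–carbon bond and two stereocentres are formed in the ring-closing step; the reaction type is established for cyclic ethers; C7 comes from the chiral pool.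
- Against it here: the closure is expected to place the C12 hydroxyl trans to the C13 substituent, whereas bromination with inversion needs the cis alcohol, so C12 would have to be inverted first. The vinyl group must be reduced to ethyl selectively. The aldehyde of A6 is β,γ-unsaturated to the chloroalkene and prone to move into conjugation, and the Lewis acid must spare the PMB ether.
- Comparison: the alternative is the better in the number of stereocentres set by the ring closure (two against one) and the equal of the chosen plan in using the cis chloroalkene to bring the chain ends together. The chosen plan is ahead because C12 arrives with the configuration needed for the bromination and C13 already carries the ethyl group, which saves the inversion and the hydrogenation.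

Key step: step 10

Remarks on the chemistry: target numbering C1–C15 is used in the explanations. The ring chloroalkene is E by the CIP rules although the carbon chain is cis, so the cyclisation substrate 17 is the (2E,5E)-dienyl carbonate; it is made as the tert-butyl carbonate so that ionisation releases non-nucleophilic tert-butoxide instead of methoxide. The vinyl group of 5 becomes the alkyne of 10 by a one-carbon homologation, not a direct conversion.
Assumption: the (Sa,S,S) antipode of the phosphoramidite is taken, by the empirical facial rule for this ligand family, to be the one that directs the alkoxide to the Re face of C7; if the rule points the other way, the mirror-image ligand is meant.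

## Route

Step 1
Reactants: 1 propanal; 2 allyl methoxymethyl ether
Product: 5 (3R,4R)-4-(methoxymethoxy)hex-5-en-3-ol, via (Z)-3-(methoxymethoxy)allylbis(isopinocampheyl)borane 3 (not isolated), via (3R,4R)-4-(methoxymethoxy)hex-5-en-3-yl bis(isopinocampheyl)borinate 4 (not isolated)
Conditions: 2, s-BuLi, THF, −78 °C; (−)-Ipc2BOMe; BF3·OEt2; 1, −78 °C; then NaOH, H2O2, 0 °C → rt
Reagents that add atoms: none
Why: Brown (Z)-γ-alkoxyallylboration: the lithiated allyl ether gives the (Z)-allylborane 3, which adds to propanal through a chair transition state so that C12 and C13 come out syn, and the isopinocampheyl groups from (+)-α-pinene direct attack to the Si face of the aldehyde, which should give 3R,4R (12R,13R). O12 leaves the step as the MOM ether and O13 free, the differentiation needed later.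

Step 2
Reactants: 5 (3R,4R)-4-(methoxymethoxy)hex-5-en-3-ol
Product: 6 tert-butyl{[(3R,4R)-4-(methoxymethoxy)hex-5-en-3-yl]oxy}dimethylsilane
Conditions: TBSCl, imidazole, DMF, rt
Reagents that add atoms: tert-butyldimethylsilyl chloride, CC(C)(C)[Si](C)(C)Cl
Why: Standard silylation of a secondary alcohol; the silyl ether shields O13 from oxidation and keeps it from attacking the iodonium ion in step 6.

Step 3
Reactants: 6 tert-butyl{[(3R,4R)-4-(methoxymethoxy)hex-5-en-3-yl]oxy}dimethylsilane
Product: 8 (3R,4R)-4-[(tert-butyldimethylsilyl)oxy]-3-(methoxymethoxy)hexan-1-ol, via B-alkyl-9-borabicyclo[3.3.1]nonane 7 (not isolated)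
Conditions: 9-BBN-H, THF, 0 °C → rt; then NaOH, H2O2, 0 °C
Reagents that add atoms: hydrogen peroxide, OO
Why: Anti-Markovnikov hydroboration–oxidation; 9-BBN places boron on the terminal carbon of the monosubstituted alkene and the oxidation touches no stereocentre.

Step 4
Reactants: 8 (3R,4R)-4-[(tert-butyldimethylsilyl)oxy]-3-(methoxymethoxy)hexan-1-ol
Product: 9 (3R,4R)-4-[(tert-butyldimethylsilyl)oxy]-3-(methoxymethoxy)hexanal
Conditions: Dess–Martin periodinane, CH2Cl2, 0 °C → rt
Reagents that add atoms: none
Why: Dess–Martin oxidation of a primary alcohol under non-basic conditions, which avoids β-elimination of the MOM ether; the aldehyde is used at once.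

Step 5
Reactants: 9 (3R,4R)-4-[(tert-butyldimethylsilyl)oxy]-3-(methoxymethoxy)hexanal
Product: 10 tert-butyl{[(3R,4R)-4-(methoxymethoxy)hept-6-yn-3-yl]oxy}dimethylsilane
Conditions: dimethyl (1-diazo-2-oxopropyl)phosphonate, K2CO3, MeOH, 0 °C → rt
Reagents that add atoms: dimethyl (1-diazo-2-oxopropyl)phosphonate, CC(=O)C(=[N+]=[N-])P(=O)(OC)OC
Why: Ohira–Bestmann (Seyferth–Gilbert) homologation: the diazomethylphosphonate anion formed by methanolysis adds to the aldehyde and the alkylidene carbene rearranges to the terminal alkyne, which supplies C9. The mild carbonate base should leave the β-alkoxy centre intact.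

Step 6
Reactants: 10 tert-butyl{[(3R,4R)-4-(methoxymethoxy)hept-6-yn-3-yl]oxy}dimethylsilane; 11 iodine monochloride
Product: 12 tert-butyl{[(3R,4R,6E)-6-chloro-7-iodo-4-(methoxymethoxy)hept-6-en-3-yl]oxy}dimethylsilane
Conditions: ICl, CH2Cl2, −78 °C
Reagents that add atoms: none
Why: Electrophilic iodochlorination of a terminal alkyne: iodine goes to the terminal carbon and chloride opens the iodonium ion anti at the internal carbon, which puts Cl on C10 trans to iodine and so C11 cis to the future C8. Low temperature and the non-polar solvent favour capture by chloride over participation of the acetal or silyl ether oxygen.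

Step 7
Reactants: 12 tert-butyl{[(3R,4R,6E)-6-chloro-7-iodo-4-(methoxymethoxy)hept-6-en-3-yl]oxy}dimethylsilane; 13 allyltributylstannane
Product: 14 tert-butyl{[(3R,4R,6E)-6-chloro-4-(methoxymethoxy)deca-6,9-dien-3-yl]oxy}dimethylsilane
Conditions: Pd2(dba)3 (2.5 mol %), AsPh3 (20 mol %), DMF, 50 °C
Reagents that add atoms: none
Why: Stille coupling: zerovalent palladium inserts into the C–I bond only (the vinyl C–Cl bond is inert here) and the allyl group is transferred with retention of the alkene geometry, giving the skipped diene. The mild fluoride-free conditions limit isomerisation into conjugation and spare the silyl ether.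

Step 8
Reactants: 14 tert-butyl{[(3R,4R,6E)-6-chloro-4-(methoxymethoxy)deca-6,9-dien-3-yl]oxy}dimethylsilane
Product: 15 (3R,4R,6E)-6-chloro-4-(methoxymethoxy)deca-6,9-dien-3-ol
Conditions: n-Bu4NF, THF, 0 °C → rt
Reagents that add atoms: none
Why: Fluoride cleavage of the silyl ether; it is done before the carbonate is introduced, so no base-sensitive group is present.

Step 9
Reactants: 15 (3R,4R,6E)-6-chloro-4-(methoxymethoxy)deca-6,9-dien-3-ol; 16 allyl tert-butyl carbonate
Product: 17 tert-butyl (2E,5E,8R,9R)-6-chloro-9-hydroxy-8-(methoxymethoxy)undeca-2,5-dien-1-yl carbonate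
Conditions: 16 (4 equiv), second-generation Hoveyda–Grubbs catalyst RuCl2(H2IMes)(=CH-C6H4-2-O-i-Pr) (5 mol %), CH2Cl2, 40 °C
Reagents that add atoms: none
Why: Olefin cross-metathesis between the terminal alkene of 15 and an allylic carbonate used in excess; the trisubstituted chloroalkene should not take part and the thermodynamically favoured E alkene should dominate.

Step 10
Reactants: 17 tert-butyl (2E,5E,8R,9R)-6-chloro-9-hydroxy-8-(methoxymethoxy)undeca-2,5-dien-1-yl carbonate
Product: 18 (2R,3R,5E,8R)-5-chloro-8-ethenyl-2-ethyl-3-(methoxymethoxy)-3,4,7,8-tetrahydro-2H-oxocine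
Conditions: [Ir(cod)Cl]2 (4 mol %), (Sa,S,S)-O,O′-(1,1′-binaphthalene-2,2′-diyl) N,N-bis[1-(2-methoxyphenyl)ethyl]phosphoramidite (8 mol %), 1,5,7-triazabicyclo[4.4.0]dec-5-ene (10 mol %), THF, 50 °C, slow addition to 0.005 M
Reagents that add atoms: none
Why: Proposed new method: the cyclometalated iridium–phosphoramidite complex (univalent iridium) ionises the tert-butyl carbonate of 17 with loss of CO2 to an η3-allyl complex of trivalent iridium spanning C5–C7, the tert-butoxide set free deprotonates O13–H, and the alkoxide attacks the substituted terminus C7 on the face anti to the metal. The closest known reactions are the iridium–phosphoramidite intramolecular allylic etherifications and aminations that give five- to seven-membered 2-vinyl heterocycles, of which this is an eight-membered extension. The oxocene is closed in the 8-exo mode (C6 and C5 stay outside the ring), whereas the ten-membered ether would need attack at the unsubstituted terminus C5, which iridium disfavours. The new stereocentre C7 is set by the ligand, which should expose the Re face of C7 to the alkoxide and give 7R; this is also the configuration the substrate prefers, because it places vinyl and ethyl cis across the ring oxygen. The step needs branched over linear attack, ring closure over oligomerisation, and substitution over loss of a C8 proton to a triene. These are served by the iridium catalyst, by slow addition at high dilution, by the cis C9=C10 bond that holds O13 near C7, and by a leaving group that releases no competing nucleophile. The MOM ether keeps O12 from closing the seven-membered ring.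

Step 11
Reactants: 18 (2R,3R,5E,8R)-5-chloro-8-ethenyl-2-ethyl-3-(methoxymethoxy)-3,4,7,8-tetrahydro-2H-oxocine
Product: 19 (2R,3R,5E,8R)-5-chloro-8-ethenyl-2-ethyl-3,4,7,8-tetrahydro-2H-oxocin-3-ol
Conditions: conc. HCl (cat.), MeOH, 45 °C
Reagents that add atoms: none
Why: Acid-catalysed acetal exchange removes the MOM group as dimethoxymethane; the vinyl chloride, the terminal alkene and the ring ether should be stable to dilute acid in methanol.

Step 12
Reactants: 19 (2R,3R,5E,8R)-5-chloro-8-ethenyl-2-ethyl-3,4,7,8-tetrahydro-2H-oxocin-3-ol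
Product: 20 (2R,3S,5E,8R)-3-bromo-5-chloro-8-ethenyl-2-ethyl-3,4,7,8-tetrahydro-2H-oxocine
Conditions: CBr4, P(n-C8H17)3, toluene, 70 °C
Reagents that add atoms: carbon tetrabromide, BrC(Br)(Br)Br
Why: Appel-type bromination: the alkoxyphosphonium ion is displaced by bromide in an SN2 step, so the cis alcohol (12R) should become the trans bromide (12S); the trialkylphosphine in toluene is the variant established for β-alkoxy alcohols on oxocenes. Because O12 is the only hydroxyl at this stage, O6 never needs protection.

Step 13
Reactants: 20 (2R,3S,5E,8R)-3-bromo-5-chloro-8-ethenyl-2-ethyl-3,4,7,8-tetrahydro-2H-oxocine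
Product: 22 (2R,4E,7S,8R)-7-bromo-5-chloro-8-ethyl-3,6,7,8-tetrahydro-2H-oxocine-2-carbaldehyde, via 1-[(2R,4E,7S,8R)-7-bromo-5-chloro-8-ethyl-3,6,7,8-tetrahydro-2H-oxocin-2-yl]ethane-1,2-diol 21 (not isolated)
Conditions: OsO4 (2 mol %), NaIO4, 2,6-lutidine, dioxane–H2O (3:1), rt
Reagents that add atoms: osmium tetroxide, O=[Os](=O)(=O)=O; sodium periodate, [Na+].[O-]I(=O)(=O)=O
Why: Lemieux–Johnson cleavage: OsO4 should dihydroxylate the monosubstituted vinyl group much faster than the electron-poor trisubstituted chloroalkene, and periodate cleaves diol 21 to the aldehyde. The lutidine buffer suppresses epimerisation at C7.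

Step 14
Reactants: 22 (2R,4E,7S,8R)-7-bromo-5-chloro-8-ethyl-3,6,7,8-tetrahydro-2H-oxocine-2-carbaldehyde; 23 allyl chloride
Product: 26 (1S,2S)-1-[(2R,4E,7S,8R)-7-bromo-5-chloro-8-ethyl-3,6,7,8-tetrahydro-2H-oxocin-2-yl]-2-chlorobut-3-en-1-ol, via (Z)-3-chloroallylbis(isopinocampheyl)borane 24 (not isolated), via O-boryl chlorohydrin adduct 25 (not isolated)
Conditions: 23, LiN(c-C6H11)2 (from HN(c-C6H11)2 and n-BuLi), (+)-Ipc2BOMe, THF–Et2O, −95 °C; BF3·OEt2; 22, −95 °C; then HOCH2CH2NH2, rt
Reagents that add atoms: none
Why: (Z)-γ-Chloroallylboration of the Brown type: the (Z)-allylborane 24 adds through a chair transition state to give the syn chlorohydrin, and the isopinocampheyl groups from (−)-α-pinene direct attack to the Re face of the aldehyde, which should set 6S and with it 5S. Reagent control has to override the intrinsic preference of the α-alkoxy aldehyde for the 6,7-anti product; the base-free, non-oxidative work-up keeps chlorohydrin and bromide intact.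

Step 15
Reactants: 27 vinyl bromide; 28 (triisopropylsilyl)acetylene
Product: 29 (but-3-en-1-yn-1-yl)tri(propan-2-yl)silane
Conditions: Pd(PPh3)4 (2 mol %), CuI (4 mol %), i-Pr2NH, THF, 0 °C → rt
Reagents that add atoms: none
Why: Sonogashira coupling of a vinyl bromide with a terminal alkyne; the bulky silyl group makes the small enyne easy to handle.

Step 16
Reactants: 26 (1S,2S)-1-[(2R,4E,7S,8R)-7-bromo-5-chloro-8-ethyl-3,6,7,8-tetrahydro-2H-oxocin-2-yl]-2-chlorobut-3-en-1-ol; 29 (but-3-en-1-yn-1-yl)tri(propan-2-yl)silane
Product: 30 (1S,2S,3Z)-1-[(2R,4E,7S,8R)-7-bromo-5-chloro-8-ethyl-3,6,7,8-tetrahydro-2H-oxocin-2-yl]-2-chloro-6-[tri(propan-2-yl)silyl]hex-3-en-5-yn-1-ol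
Conditions: 29 (3 equiv), second-generation Grubbs catalyst RuCl2(H2IMes)(PCy3)(=CHPh) (10 mol %), CH2Cl2, 40 °C
Reagents that add atoms: none
Why: Cross-metathesis of a terminal alkene with a conjugated silyl enyne, a reaction type that is kinetically Z-selective because the slim alkynyl group can sit cis in the metallacyclobutane. The ring chloroalkene is inert to the catalyst and the free hydroxyl should be tolerated.

Step 17
Reactants: 30 (1S,2S,3Z)-1-[(2R,4E,7S,8R)-7-bromo-5-chloro-8-ethyl-3,6,7,8-tetrahydro-2H-oxocin-2-yl]-2-chloro-6-[tri(propan-2-yl)silyl]hex-3-en-5-yn-1-ol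
Product: 31 (1S,2S,3Z)-1-[(2R,4E,7S,8R)-7-bromo-5-chloro-8-ethyl-3,6,7,8-tetrahydro-2H-oxocin-2-yl]-2-chlorohex-3-en-5-yn-1-ol
Conditions: n-Bu4NF, AcOH (1:1), THF, 0 °C
Reagents that add atoms: none
Why: Fluoride cleavage of the alkynyl C–Si bond; buffering with acetic acid keeps O6–H protonated, so the chlorohydrin should not close to the epoxide and the bromide should not eliminate.

## Compound list

1 | propanal | CCC=O | starting material
2 | allyl methoxymethyl ether [3-(methoxymethoxy)prop-1-ene] | C=CCOCOC | starting material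
3 | [(2Z)-3-(methoxymethoxy)prop-2-en-1-yl]bis(isopinocampheyl)borane, Ipc from (+)-α-pinene (formed in situ) | COCO/C=C\CB([C@@H]1C[C@@H]2C[C@H]([C@H]1C)C2(C)C)[C@@H]1C[C@@H]2C[C@H]([C@H]1C)C2(C)C | intermediate
4 | (3R,4R)-4-(methoxymethoxy)hex-5-en-3-yl bis(isopinocampheyl)borinate (formed in situ) | C=C[C@@H](OCOC)[C@@H](CC)OB([C@@H]1C[C@@H]2C[C@H]([C@H]1C)C2(C)C)[C@@H]1C[C@@H]2C[C@H]([C@H]1C)C2(C)C | intermediate
5 | (3R,4R)-4-(methoxymethoxy)hex-5-en-3-ol | C=C[C@@H](OCOC)[C@@H](CC)O | intermediate
6 | tert-butyl{[(3R,4R)-4-(methoxymethoxy)hex-5-en-3-yl]oxy}dimethylsilane | C=C[C@@H](OCOC)[C@@H](CC)O[Si](C)(C)C(C)(C)C | intermediate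
7 | 9-{(3R,4R)-4-[(tert-butyldimethylsilyl)oxy]-3-(methoxymethoxy)hexyl}-9-borabicyclo[3.3.1]nonane (formed in situ) | B1(CC[C@@H](OCOC)[C@@H](CC)O[Si](C)(C)C(C)(C)C)C2CCCC1CCC2 | intermediate
8 | (3R,4R)-4-[(tert-butyldimethylsilyl)oxy]-3-(methoxymethoxy)hexan-1-ol | OCC[C@@H](OCOC)[C@@H](CC)O[Si](C)(C)C(C)(C)C | intermediate
9 | (3R,4R)-4-[(tert-butyldimethylsilyl)oxy]-3-(methoxymethoxy)hexanal | O=CC[C@@H](OCOC)[C@@H](CC)O[Si](C)(C)C(C)(C)C | intermediate
10 | tert-butyl{[(3R,4R)-4-(methoxymethoxy)hept-6-yn-3-yl]oxy}dimethylsilane | C#CC[C@@H](OCOC)[C@@H](CC)O[Si](C)(C)C(C)(C)C | intermediate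
11 | iodine monochloride | ClI | starting material
12 | tert-butyl{[(3R,4R,6E)-6-chloro-7-iodo-4-(methoxymethoxy)hept-6-en-3-yl]oxy}dimethylsilane | I/C=C(/Cl)C[C@@H](OCOC)[C@@H](CC)O[Si](C)(C)C(C)(C)C | intermediate
13 | allyltributylstannane | CCCC[Sn](CCCC)(CCCC)CC=C | starting material
14 | tert-butyl{[(3R,4R,6E)-6-chloro-4-(methoxymethoxy)deca-6,9-dien-3-yl]oxy}dimethylsilane | C=CC/C=C(/Cl)C[C@@H](OCOC)[C@@H](CC)O[Si](C)(C)C(C)(C)C | intermediate
15 | (3R,4R,6E)-6-chloro-4-(methoxymethoxy)deca-6,9-dien-3-ol | C=CC/C=C(/Cl)C[C@@H](OCOC)[C@@H](CC)O | intermediate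
16 | allyl tert-butyl carbonate | C=CCOC(=O)OC(C)(C)C | starting material
17 | tert-butyl (2E,5E,8R,9R)-6-chloro-9-hydroxy-8-(methoxymethoxy)undeca-2,5-dien-1-yl carbonate | CC(C)(C)OC(=O)OC/C=C/C/C=C(/Cl)C[C@@H](OCOC)[C@@H](CC)O | intermediate
18 | (2R,3R,5E,8R)-5-chloro-8-ethenyl-2-ethyl-3-(methoxymethoxy)-3,4,7,8-tetrahydro-2H-oxocine | C=C[C@H]1C/C=C(/Cl)C[C@@H](OCOC)[C@@H](CC)O1 | intermediate
19 | (2R,3R,5E,8R)-5-chloro-8-ethenyl-2-ethyl-3,4,7,8-tetrahydro-2H-oxocin-3-ol | C=C[C@H]1C/C=C(/Cl)C[C@@H](O)[C@@H](CC)O1 | intermediate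
20 | (2R,3S,5E,8R)-3-bromo-5-chloro-8-ethenyl-2-ethyl-3,4,7,8-tetrahydro-2H-oxocine | C=C[C@H]1C/C=C(/Cl)C[C@H](Br)[C@@H](CC)O1 | intermediate
21 | 1-[(2R,4E,7S,8R)-7-bromo-5-chloro-8-ethyl-3,6,7,8-tetrahydro-2H-oxocin-2-yl]ethane-1,2-diol, both C1 epimers (formed in situ) | OCC(O)[C@H]1C/C=C(/Cl)C[C@H](Br)[C@@H](CC)O1 | intermediate
22 | (2R,4E,7S,8R)-7-bromo-5-chloro-8-ethyl-3,6,7,8-tetrahydro-2H-oxocine-2-carbaldehyde | O=C[C@H]1C/C=C(/Cl)C[C@H](Br)[C@@H](CC)O1 | intermediate
23 | allyl chloride | C=CCCl | starting material
24 | [(2Z)-3-chloroprop-2-en-1-yl]bis(isopinocampheyl)borane, Ipc from (−)-α-pinene (formed in situ) | Cl/C=C\CB([C@H]1C[C@H]2C[C@@H]([C@@H]1C)C2(C)C)[C@H]1C[C@H]2C[C@@H]([C@@H]1C)C2(C)C | intermediate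
25 | (1S,2S)-1-[(2R,4E,7S,8R)-7-bromo-5-chloro-8-ethyl-3,6,7,8-tetrahydro-2H-oxocin-2-yl]-2-chlorobut-3-en-1-yl bis(isopinocampheyl)borinate (formed in situ) | C=C[C@H](Cl)[C@@H](OB([C@H]2C[C@H]3C[C@@H]([C@@H]2C)C3(C)C)[C@H]2C[C@H]3C[C@@H]([C@@H]2C)C3(C)C)[C@H]1C/C=C(/Cl)C[C@H](Br)[C@@H](CC)O1 | intermediate
26 | (1S,2S)-1-[(2R,4E,7S,8R)-7-bromo-5-chloro-8-ethyl-3,6,7,8-tetrahydro-2H-oxocin-2-yl]-2-chlorobut-3-en-1-ol | C=C[C@H](Cl)[C@@H](O)[C@H]1C/C=C(/Cl)C[C@H](Br)[C@@H](CC)O1 | intermediate
27 | vinyl bromide | C=CBr | starting material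
28 | (triisopropylsilyl)acetylene | C#C[Si](C(C)C)(C(C)C)C(C)C | starting material
29 | (but-3-en-1-yn-1-yl)tri(propan-2-yl)silane | C=CC#C[Si](C(C)C)(C(C)C)C(C)C | intermediate
30 | (1S,2S,3Z)-1-[(2R,4E,7S,8R)-7-bromo-5-chloro-8-ethyl-3,6,7,8-tetrahydro-2H-oxocin-2-yl]-2-chloro-6-[tri(propan-2-yl)silyl]hex-3-en-5-yn-1-ol | CC(C)[Si](C(C)C)(C(C)C)C#C/C=C\[C@H](Cl)[C@@H](O)[C@H]1C/C=C(/Cl)C[C@H](Br)[C@@H](CC)O1 | intermediate
31 | (1S,2S,3Z)-1-[(2R,4E,7S,8R)-7-bromo-5-chloro-8-ethyl-3,6,7,8-tetrahydro-2H-oxocin-2-yl]-2-chlorohex-3-en-5-yn-1-ol | C#C/C=C\[C@H](Cl)[C@@H](O)[C@H]1C/C=C(/Cl)C[C@H](Br)[C@@H](CC)O1 | target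

## Step count and least certain steps

Total: 17 steps. Longest linear sequence: 16 steps (steps 1–14, 16 and 17); step 15 is a one-step side branch.

**Step 10 (key step, proposed new method).** The slow eight-membered closure may let other pathways take over: intermolecular etherification to oligomers, loss of a doubly allylic C8 proton from the allyl complex to a conjugated triene, attack at C5, poor facial selectivity if ligand and substrate preferences do not match, and re-ionisation of the allylic ether product.
Fallback (known chemistry): the intramolecular amide enolate alkylation, an established route to cis-2,8-disubstituted oxocenes, which forms C7–C8 instead of O–C7. It sets out from 12. Fluoride (n-Bu4NF, THF) removes the silyl group to give (3R,4R,6E)-6-chloro-7-iodo-4-(methoxymethoxy)hept-6-en-3-ol F1. O-Alkylation with 2-chloro-N,N-dimethylacetamide (NaH, THF–DMF, 0 °C) gives the glycolamide ether F2. Stille hydroxymethylation (Bu3SnCH2OH, Pd(PPh3)4, dioxane, 90 °C) gives the allylic alcohol F3. MsCl, 2,4,6-collidine and LiCl in DMF give the allylic chloride F4. LiN(SiMe3)2 in THF closes the ring by 8-exo-tet alkylation of the amide enolate to the cis oxocene amide F5. MOM removal (HCl, MeOH) gives the hydroxy amide F6, and CBr4/P(n-C8H17)3 gives the bromo amide F7 with inversion. Cp2Zr(H)Cl in THF reduces the amide to the aldehyde, and the route is rejoined at 22.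

**Step 14.** Facial selectivity may be poor, because the reagent has to act against the intrinsic bias of the α-alkoxy aldehyde (mismatched double diastereoselection); epimerisation of the aldehyde at C7 and epoxide closure on work-up are further risks.
Fallback: an auxiliary-controlled aldol, which sets out from 22. Boron aldol addition of (R)-4-benzyl-3-(chloroacetyl)-1,3-oxazolidin-2-one (n-Bu2BOTf, i-Pr2NEt, CH2Cl2, −78 °C) gives the syn α-chloro-β-hydroxy imide F8. Et3SiOTf/2,6-lutidine gives the triethylsilyl ether F9. LiBH4 (Et2O, MeOH, 0 °C) removes the auxiliary to give the primary alcohol F10, and Dess–Martin oxidation gives the α-chloro aldehyde F11. Peterson olefination with lithiated 1,3-bis(triisopropylsilyl)propyne (n-BuLi, THF, −78 °C) gives the bis-silylated (Z)-enyne F12. n-Bu4NF/AcOH removes both silyl groups, and the route is rejoined at 31; this path also bypasses step 16.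

**Step 16.** Conversion may be low, because an alkene carrying an allylic chloride is a sluggish metathesis partner; alkene migration by ruthenium hydrides and loss of Z-selectivity by secondary metathesis are also possible.
Fallback: olefination of an aldehyde, which sets out from 26. Et3SiOTf/2,6-lutidine gives the triethylsilyl ether F13. OsO4/NaIO4 cleaves its terminal vinyl group to the α-chloro aldehyde F11 (the same compound as in the fallback for step 14). The Peterson olefination and desilylation described there lead through the bis-silylated (Z)-enyne F12 to 31.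

**Step 12.** Participation of the ring oxygen in the ionising C12–O bond (retention or ring contraction) or E2 elimination towards C11 may compete with the SN2 displacement.
Fallback: a two-stage sulfonate displacement, which sets out from 19. ClCH2SO2Cl/2,6-lutidine (CH2Cl2, 0 °C) gives the chloromethanesulfonate F14, and LiBr in THF displaces it with inversion under milder, non-phosphonium conditions; the route is rejoined at 20.

## Further compounds

F1 | step 10 | (3R,4R,6E)-6-chloro-7-iodo-4-(methoxymethoxy)hept-6-en-3-ol | I/C=C(/Cl)C[C@@H](OCOC)[C@@H](CC)O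
F2 | step 10 | 2-{[(3R,4R,6E)-6-chloro-7-iodo-4-(methoxymethoxy)hept-6-en-3-yl]oxy}-N,N-dimethylacetamide | I/C=C(/Cl)C[C@@H](OCOC)[C@@H](CC)OCC(=O)N(C)C
F3 | step 10 | 2-{[(3R,4R,6E)-6-chloro-8-hydroxy-4-(methoxymethoxy)oct-6-en-3-yl]oxy}-N,N-dimethylacetamide | OC/C=C(/Cl)C[C@@H](OCOC)[C@@H](CC)OCC(=O)N(C)C
F4 | step 10 | 2-{[(3R,4R,6E)-6,8-dichloro-4-(methoxymethoxy)oct-6-en-3-yl]oxy}-N,N-dimethylacetamide | ClC/C=C(/Cl)C[C@@H](OCOC)[C@@H](CC)OCC(=O)N(C)C
F5 | step 10 | (2R,4E,7R,8R)-5-chloro-8-ethyl-7-(methoxymethoxy)-N,N-dimethyl-3,6,7,8-tetrahydro-2H-oxocine-2-carboxamide | CN(C)C(=O)[C@H]1C/C=C(/Cl)C[C@@H](OCOC)[C@@H](CC)O1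
F6 | step 10 | (2R,4E,7R,8R)-5-chloro-8-ethyl-7-hydroxy-N,N-dimethyl-3,6,7,8-tetrahydro-2H-oxocine-2-carboxamide | CN(C)C(=O)[C@H]1C/C=C(/Cl)C[C@@H](O)[C@@H](CC)O1
F7 | step 10 | (2R,4E,7S,8R)-7-bromo-5-chloro-8-ethyl-N,N-dimethyl-3,6,7,8-tetrahydro-2H-oxocine-2-carboxamide | CN(C)C(=O)[C@H]1C/C=C(/Cl)C[C@H](Br)[C@@H](CC)O1
F8 | step 14 | (4R)-4-benzyl-3-{(2R,3S)-3-[(2R,4E,7S,8R)-7-bromo-5-chloro-8-ethyl-3,6,7,8-tetrahydro-2H-oxocin-2-yl]-2-chloro-3-hydroxypropanoyl}-1,3-oxazolidin-2-one | O=C([C@H](Cl)[C@@H](O)[C@H]1C/C=C(/Cl)C[C@H](Br)[C@@H](CC)O1)N1C(=O)OC[C@H]1Cc1ccccc1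
F9 | step 14 | (4R)-4-benzyl-3-{(2R,3S)-3-[(2R,4E,7S,8R)-7-bromo-5-chloro-8-ethyl-3,6,7,8-tetrahydro-2H-oxocin-2-yl]-2-chloro-3-[(triethylsilyl)oxy]propanoyl}-1,3-oxazolidin-2-one | O=C([C@H](Cl)[C@@H](O[Si](CC)(CC)CC)[C@H]1C/C=C(/Cl)C[C@H](Br)[C@@H](CC)O1)N1C(=O)OC[C@H]1Cc1ccccc1
F10 | step 14 | (2S,3S)-3-[(2R,4E,7S,8R)-7-bromo-5-chloro-8-ethyl-3,6,7,8-tetrahydro-2H-oxocin-2-yl]-2-chloro-3-[(triethylsilyl)oxy]propan-1-ol | OC[C@H](Cl)[C@@H](O[Si](CC)(CC)CC)[C@H]1C/C=C(/Cl)C[C@H](Br)[C@@H](CC)O1
F11 | step 14 | (2R,3S)-3-[(2R,4E,7S,8R)-7-bromo-5-chloro-8-ethyl-3,6,7,8-tetrahydro-2H-oxocin-2-yl]-2-chloro-3-[(triethylsilyl)oxy]propanal | O=C[C@H](Cl)[C@@H](O[Si](CC)(CC)CC)[C@H]1C/C=C(/Cl)C[C@H](Br)[C@@H](CC)O1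
F12 | step 14 | {[(1S,2S,3Z)-1-[(2R,4E,7S,8R)-7-bromo-5-chloro-8-ethyl-3,6,7,8-tetrahydro-2H-oxocin-2-yl]-2-chloro-6-[tri(propan-2-yl)silyl]hex-3-en-5-yn-1-yl]oxy}triethylsilane | CC(C)[Si](C(C)C)(C(C)C)C#C/C=C\[C@H](Cl)[C@@H](O[Si](CC)(CC)CC)[C@H]1C/C=C(/Cl)C[C@H](Br)[C@@H](CC)O1
F13 | step 16 | {[(1S,2S)-1-[(2R,4E,7S,8R)-7-bromo-5-chloro-8-ethyl-3,6,7,8-tetrahydro-2H-oxocin-2-yl]-2-chlorobut-3-en-1-yl]oxy}triethylsilane | C=C[C@H](Cl)[C@@H](O[Si](CC)(CC)CC)[C@H]1C/C=C(/Cl)C[C@H](Br)[C@@H](CC)O1
F14 | step 12 | (2R,3R,5E,8R)-5-chloro-8-ethenyl-2-ethyl-3,4,7,8-tetrahydro-2H-oxocin-3-yl chloromethanesulfonate | C=C[C@H]1C/C=C(/Cl)C[C@@H](OS(=O)(=O)CCl)[C@@H](CC)O1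
A1 | alternative 1 | (5E,8R)-8-[(benzyloxy)methyl]-5-chloro-3,4,7,8-tetrahydro-2H-oxocin-2-one | c1ccccc1COC[C@H]1C/C=C(/Cl)CCC(=O)O1
A2 | alternative 1 | (4R)-4-[(benzyloxy)methyl]-6-(1-chloroethenyl)-2-methylidene-1,3-dioxane (either C6 epimer) | c1ccccc1COC[C@H]1CC(C(Cl)=C)OC(=C)O1
A3 | alternative 2 | (2R,5E,7R,8R)-5-chloro-8-ethyl-7-(methoxymethoxy)-2-{[(4-methoxyphenyl)methoxy]methyl}-2,3,7,8-tetrahydro-4H-oxocin-4-one | COc1ccc(COC[C@H]2CC(=O)/C(Cl)=C\[C@@H](OCOC)[C@@H](CC)O2)cc1
A4 | alternative 2 | (2R,3R,7R)-2-ethyl-3-(methoxymethoxy)-7-{[(4-methoxyphenyl)methoxy]methyl}-5-[(trimethylsilyl)oxy]-2,3,6,7-tetrahydrooxepine | COc1ccc(COC[C@H]2CC(O[Si](C)(C)C)=C[C@@H](OCOC)[C@@H](CC)O2)cc1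
A5 | alternative 3 | (2R,3S,5E,8R)-5-chloro-2-ethenyl-8-{[(4-methoxyphenyl)methoxy]methyl}-3,4,7,8-tetrahydro-2H-oxocin-3-ol | COc1ccc(COC[C@H]2C/C=C(/Cl)C[C@H](O)[C@@H](C=C)O2)cc1
A6 | alternative 3 | (3E,6R)-3-chloro-7-[(4-methoxyphenyl)methoxy]-6-{[(1Z)-3-(tributylstannyl)prop-1-en-1-yl]oxy}hept-3-enal | CCCC[Sn](CCCC)(CCCC)C/C=C\O[C@@H](COCc1ccc(OC)cc1)C/C=C(/Cl)CC=O
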